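**Strategy.** The tetrahydropyridine (ring A) is made last by inserting nitrogen into a cyclopentane. In ring A the imine carbon C2 carries the methyl group and sits between C3 (O-acyl) and, across N1, C6 (alkyl chain). Removing N1 leaves a 1-methylcyclopentane whose C2 acyloxy and C5 alkyl groups are cis. Acid converts a tertiary azide on that carbon into the N1–C6 and C2=N bonds in one operation, expanding the ring with retention at C6 and erasing the azide-bearing stereocentre. The precursor is the macrodilactone that already holds the all-cis piperidine (ring B) and a 1-azido-1-methylcyclopentane, assembled from an azido cyclopentanol and an N-Boc piperidine acid by esterification and macrolactonisation.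

Key step: step 17

Remark: the azide-bearing carbon of the precursor is taken as S (azide trans to acyloxy and chain), the epimer that azidation anti to the chain delivers; because a hydroxyl-directed hydrogenation of an exocyclic alkene would place the chain trans to oxygen, the cis pair is set by conjugate addition and ketone reduction.

**Route**

Step 1
Reactants: 1 8-bromooctan-1-ol
Product: 2 (8-bromooctyloxy)(tert-butyl)dimethylsilane
Conditions: TBSCl, imidazole, DMF, 0 °C to rt
Reagents that add atoms: tert-butyldimethylsilyl chloride, CC(C)(C)[Si](C)(C)Cl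
Why: Imidazole-promoted silyl ether formation protects the primary oxygen that later becomes the carboxyl terminus and allows the bromide to be converted into a Grignard reagent.

Step 2
Reactants: 2 (8-bromooctyloxy)(tert-butyl)dimethylsilane; 3 2-methylcyclopent-2-en-1-one
Product: 6 tert-butyldimethyl({8-[(1R)-2-methyl-3-(trimethylsilyloxy)cyclopent-2-en-1-yl]octyl}oxy)silane, via Grignard reagent 4 (not isolated), via magnesium enolate 5 (not isolated)
Conditions: Mg, Et2O, rt; then 3, Cu(OTf)2 (3 mol %), chiral BINOL-derived phosphoramidite (6 mol %), Et2O, −30 °C; then TMSCl, Et3N, −30 °C to rt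
Reagents that add atoms: chlorotrimethylsilane, C[Si](C)(C)Cl
Why: Copper-catalysed asymmetric conjugate addition of a Grignard reagent to an α-substituted cyclopentenone, a known substrate class for copper–phosphoramidite catalysts, should set the chain-bearing carbon as R under ligand control (ligand enantiomer chosen accordingly), and O-silylation of the magnesium enolate fixes the fully substituted enol ether for the next step.

Step 3
Reactants: 6 tert-butyldimethyl({8-[(1R)-2-methyl-3-(trimethylsilyloxy)cyclopent-2-en-1-yl]octyl}oxy)silane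
Product: 7 (2S,3R)-2-azido-3-{8-[(tert-butyldimethylsilyl)oxy]octyl}-2-methylcyclopentan-1-one
Conditions: 1-azido-1,2-benziodoxol-3(1H)-one, Zn(OTf)2 (10 mol %), CH2Cl2, 0 °C to rt
Reagents that add atoms: 1-azido-1,2-benziodoxol-3(1H)-one, [N-]=[N+]=NI1OC(=O)c2ccccc12
Why: Azide transfer from the azidoiodinane to a silyl enol ether (α-azidation of enol silanes) should give the tertiary α-azido ketone, the azide entering anti to the adjacent chain so that C2 is S, a centre that is lost again in step 17.

Step 4
Reactants: 7 (2S,3R)-2-azido-3-{8-[(tert-butyldimethylsilyl)oxy]octyl}-2-methylcyclopentan-1-one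
Product: 8 (1S,2S,3R)-2-azido-3-{8-[(tert-butyldimethylsilyl)oxy]octyl}-2-methylcyclopentan-1-ol
Conditions: (R)-2-methyl-CBS-oxazaborolidine (20 mol %), BH3·SMe2, THF, −20 °C; MeOH
Reagents that add atoms: none
Why: Corey–Bakshi–Shibata reduction of an α,α-disubstituted cyclopentanone differentiates the quaternary C2 side from the C5 methylene side, and the (R)-catalyst should deliver hydride to the face opposite the methyl group and the chain, giving the 1S alcohol with oxygen cis to the chain, so that catalyst control and the steric bias of the ring point the same way.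

Step 5
Reactants: 9 N-(benzyloxycarbonyl)-L-alanine
Product: 10 benzyl N-[(2S)-1-[methoxy(methyl)amino]-1-oxopropan-2-yl]carbamate
Conditions: MeNH(OMe)·HCl, EDC·HCl, N-methylmorpholine, CH2Cl2, 0 °C to rt
Reagents that add atoms: N,O-dimethylhydroxylamine hydrochloride, CNOC.Cl
Why: Carbodiimide amide coupling of a urethane-protected amino acid gives the Weinreb amide without loss of configuration at the α-carbon.

Step 6
Reactants: 10 benzyl N-[(2S)-1-[methoxy(methyl)amino]-1-oxopropan-2-yl]carbamate; 11 ethynyltrimethylsilane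
Product: 13 benzyl N-[(2S)-3-oxo-5-(trimethylsilyl)pent-4-yn-2-yl]carbamate, via lithium acetylide 12 (not isolated)
Conditions: 11, n-BuLi, THF, −78 °C; then 10, −78 to −20 °C; aq. NH4Cl
Reagents that add atoms: none
Why: Acylation of a lithium acetylide by a Weinreb amide stops at the ketone because the tetrahedral chelate survives until work-up, the first equivalent of acetylide serving only to deprotonate the carbamate.

Step 7
Reactants: 13 benzyl N-[(2S)-3-oxo-5-(trimethylsilyl)pent-4-yn-2-yl]carbamate
Product: 14 benzyl N-[(2S,3S)-3-hydroxy-5-(trimethylsilyl)pent-4-yn-2-yl]carbamate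
Conditions: Ru[(R,R)-TsDPEN](p-cymene) (2 mol %), i-PrOH, rt
Reagents that add atoms: none
Why: Noyori asymmetric transfer hydrogenation of an alkynyl ketone is catalyst-controlled, and the (R,R)-catalyst should deliver hydride to the face that gives the 3S carbinol, which is the syn amino alcohol needed for a cis 2-methyl-3-oxy piperidine.

Step 8
Reactants: 14 benzyl N-[(2S,3S)-3-hydroxy-5-(trimethylsilyl)pent-4-yn-2-yl]carbamate
Product: 16 benzyl N-[(2S,3S)-3-[(tert-butyldimethylsilyl)oxy]pent-4-yn-2-yl]carbamate, via bis-silyl ether 15 (not isolated)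
Conditions: TBSCl, imidazole, DMF, rt; then K2CO3, MeOH, rt
Reagents that add atoms: tert-butyldimethylsilyl chloride, CC(C)(C)[Si](C)(C)Cl
Why: Silyl ether formation protects the carbinol for the acylation and the later esterification, and carbonate-mediated methanolysis (protiodesilylation) cleaves only the alkynyl C–Si bond.

Step 9
Reactants: 16 benzyl N-[(2S,3S)-3-[(tert-butyldimethylsilyl)oxy]pent-4-yn-2-yl]carbamate; 17 methyl 9-chloro-9-oxononanoate
Product: 18 methyl (12S,13S)-13-{[(benzyloxy)carbonyl]amino}-12-[(tert-butyldimethylsilyl)oxy]-9-oxotetradec-10-ynoate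
Conditions: PdCl2(PPh3)2 (2 mol %), CuI (4 mol %), Et3N, THF, rt
Reagents that add atoms: none
Why: Acyl Sonogashira coupling of a terminal alkyne with an acid chloride gives the ynone, whose ketone carbon becomes C6 of the piperidine and whose chain already carries the ester.

Step 10
Reactants: 18 methyl (12S,13S)-13-{[(benzyloxy)carbonyl]amino}-12-[(tert-butyldimethylsilyl)oxy]-9-oxotetradec-10-ynoate
Product: 21 tert-butyl (2S,3S,6R)-3-[(tert-butyldimethylsilyl)oxy]-6-(8-methoxy-8-oxooctyl)-2-methylpiperidine-1-carboxylate, via cyclic imine 19 (not isolated), via free piperidine 20 (not isolated)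
Conditions: H2 (3 atm), 10% Pd/C, MeOH, rt; filter; then Boc2O, Et3N, 50 °C
Reagents that add atoms: di-tert-butyl dicarbonate, CC(C)(C)OC(=O)OC(=O)OC(C)(C)C
Why: One hydrogenation saturates the alkyne, cleaves the Cbz group and reduces the cyclic imine formed by condensation (intramolecular reductive amination), hydrogen adding to the face opposite the cis methyl and silyloxy groups so that C6 is R and the ring is all-cis, after which carbamoylation protects the hindered nitrogen.

Step 11
Reactants: 21 tert-butyl (2S,3S,6R)-3-[(tert-butyldimethylsilyl)oxy]-6-(8-methoxy-8-oxooctyl)-2-methylpiperidine-1-carboxylate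
Product: 22 8-[(2R,5S,6S)-1-(tert-butoxycarbonyl)-5-[(tert-butyldimethylsilyl)oxy]-6-methylpiperidin-2-yl]octanoic acid
Conditions: LiOH·H2O, THF/MeOH/H2O, rt; then aq. HCl to pH 4
Reagents that add atoms: lithium hydroxide, [Li+].[OH-]
Why: Saponification of the methyl ester with hydroxide leaves the carbamate and the silyl ether intact.

Step 12
Reactants: 8 (1S,2S,3R)-2-azido-3-{8-[(tert-butyldimethylsilyl)oxy]octyl}-2-methylcyclopentan-1-ol; 22 8-[(2R,5S,6S)-1-(tert-butoxycarbonyl)-5-[(tert-butyldimethylsilyl)oxy]-6-methylpiperidin-2-yl]octanoic acid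
Product: 24 (1S,2S,3R)-2-azido-3-{8-[(tert-butyldimethylsilyl)oxy]octyl}-2-methylcyclopentyl 8-[(2R,5S,6S)-1-(tert-butoxycarbonyl)-5-[(tert-butyldimethylsilyl)oxy]-6-methylpiperidin-2-yl]octanoate, via mixed anhydride 23 (not isolated)
Conditions: 22, 2,4,6-trichlorobenzoyl chloride, Et3N, THF, rt; then 8, DMAP, toluene, 50 °C
Reagents that add atoms: none
Why: Yamaguchi esterification through the mixed anhydride and DMAP acylates the hindered cyclopentanol with retention at the carbinol carbon, every other hydroxyl group being silylated.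

Step 13
Reactants: 24 (1S,2S,3R)-2-azido-3-{8-[(tert-butyldimethylsilyl)oxy]octyl}-2-methylcyclopentyl 8-[(2R,5S,6S)-1-(tert-butoxycarbonyl)-5-[(tert-butyldimethylsilyl)oxy]-6-methylpiperidin-2-yl]octanoate
Product: 25 (1S,2S,3R)-2-azido-3-(8-hydroxyoctyl)-2-methylcyclopentyl 8-[(2R,5S,6S)-1-(tert-butoxycarbonyl)-5-hydroxy-6-methylpiperidin-2-yl]octanoate
Conditions: HF·pyridine, pyridine, THF, 0 °C to rt
Reagents that add atoms: none
Why: Fluoride-mediated desilylation removes both silyl ethers in one operation without touching the ester, the carbamate or the azide.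

Step 14
Reactants: 25 (1S,2S,3R)-2-azido-3-(8-hydroxyoctyl)-2-methylcyclopentyl 8-[(2R,5S,6S)-1-(tert-butoxycarbonyl)-5-hydroxy-6-methylpiperidin-2-yl]octanoate
Product: 26 8-[(1R,2S,3S)-2-azido-3-({8-[(2R,5S,6S)-1-(tert-butoxycarbonyl)-5-hydroxy-6-methylpiperidin-2-yl]octanoyl}oxy)-2-methylcyclopentyl]octanoic acid
Conditions: TEMPO (20 mol %), PhI(OAc)2, MeCN/H2O, rt
Reagents that add atoms: water, O
Why: Oxoammonium (TEMPO) oxidation takes the primary alcohol through the aldehyde hydrate to the acid much faster than it attacks the hindered secondary piperidinol.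

Step 15
Reactants: 26 8-[(1R,2S,3S)-2-azido-3-({8-[(2R,5S,6S)-1-(tert-butoxycarbonyl)-5-hydroxy-6-methylpiperidin-2-yl]octanoyl}oxy)-2-methylcyclopentyl]octanoic acid
Product: 28 N-Boc azido macrodilactone (25-membered dilactone of the N-Boc all-cis piperidine and the 2-azido-2-methylcyclopentane unit), via mixed anhydride 27 (not isolated)
Conditions: 2,4,6-trichlorobenzoyl chloride, Et3N, THF, rt; then slow addition to DMAP, toluene, 80 °C, high dilution
Reagents that add atoms: none
Why: Yamaguchi macrolactonisation under high dilution closes the dilactone at the piperidinol oxygen with retention, the less hindered of the two ester-forming sites being reserved for the ring closure.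

Step 16
Reactants: 28 N-Boc azido macrodilactone
Product: 29 azido macrodilactone with free piperidine nitrogen (the rearrangement precursor)
Conditions: TFA, CH2Cl2, 0 °C; aq. NaHCO3
Reagents that add atoms: none
Why: Acidolysis of the tert-butyl carbamate by TFA, an acid too weak to activate the alkyl azide, frees the piperidine nitrogen in a separate step so that no tert-butyl cation is generated under the stronger acid of step 17.

Step 17
Reactants: 29 azido macrodilactone with free piperidine nitrogen
Product: 32 target CNP0304114.1 (macrodilactone of ring A 2-methyl-3,4,5,6-tetrahydropyridine and ring B all-cis piperidine), via aminodiazonium ion 30 (not isolated), via iminium bis(triflate) 31 (not isolated)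
Conditions: TfOH (4 equiv), CH2Cl2, 0 °C to rt; then cold aq. NaHCO3
Reagents that add atoms: none
Why: Triflic acid first protonates the piperidine nitrogen, which is thereby protected, and then the alkylated azide nitrogen to give aminodiazonium ion 30, in which the ring C–C bond antiperiplanar to the departing dinitrogen shifts from carbon to nitrogen in a concerted 1,2-migration that forms N1–C6 and leaves C2 as the iminium carbon of 31. The closest known reaction type is the acid-promoted Schmidt-type rearrangement of tertiary alkyl azides to ring-expanded cyclic imines. Ring A is closed by insertion of nitrogen into the C1–C5 bond of the cyclopentane (five to six members), not by an end-to-end cyclisation. No stereocentre is created: C6 migrates with retention and C3 is untouched, so the cis pair of the cyclopentane becomes the 3,6-cis pair of ring A while the azide-bearing carbon becomes sp2. The step needs migration of the chain-bearing ring carbon in preference to methyl and to the acyloxy-bearing ring carbon; a secondary alkyl carbon migrates better than methyl, and the acyloxy group inductively deactivates its own carbon and also disfavours ionisation to a tertiary cation.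

**Compound list**

1 | 8-bromooctan-1-ol | OCCCCCCCCBr | starting material
2 | (8-bromooctyloxy)(tert-butyl)dimethylsilane | CC(C)(C)[Si](C)(C)OCCCCCCCCBr | intermediate
3 | 2-methylcyclopent-2-en-1-one | CC1=CCCC1=O | starting material
4 | {8-[(tert-butyldimethylsilyl)oxy]octyl}magnesium bromide | CC(C)(C)[Si](C)(C)OCCCCCCCC[Mg]Br | intermediate
5 | bromomagnesium (3R)-3-{8-[(tert-butyldimethylsilyl)oxy]octyl}-2-methylcyclopent-1-en-1-olate | CC1=C(O[Mg]Br)CC[C@H]1CCCCCCCCO[Si](C)(C)C(C)(C)C | intermediate
6 | tert-butyldimethyl({8-[(1R)-2-methyl-3-(trimethylsilyloxy)cyclopent-2-en-1-yl]octyl}oxy)silane | CC1=C(O[Si](C)(C)C)CC[C@H]1CCCCCCCCO[Si](C)(C)C(C)(C)C | intermediate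
7 | (2S,3R)-2-azido-3-{8-[(tert-butyldimethylsilyl)oxy]octyl}-2-methylcyclopentan-1-one | C[C@]1(N=[N+]=[N-])[C@H](CCCCCCCCO[Si](C)(C)C(C)(C)C)CCC1=O | intermediate
8 | (1S,2S,3R)-2-azido-3-{8-[(tert-butyldimethylsilyl)oxy]octyl}-2-methylcyclopentan-1-ol | C[C@]1(N=[N+]=[N-])[C@H](CCCCCCCCO[Si](C)(C)C(C)(C)C)CC[C@@H]1O | intermediate
9 | N-(benzyloxycarbonyl)-L-alanine | C[C@H](NC(=O)OCc1ccccc1)C(=O)O | starting material
10 | benzyl N-[(2S)-1-[methoxy(methyl)amino]-1-oxopropan-2-yl]carbamate | C[C@H](NC(=O)OCc1ccccc1)C(=O)N(C)OC | intermediate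
11 | ethynyltrimethylsilane | C#C[Si](C)(C)C | starting material
12 | lithium (trimethylsilyl)acetylide | [Li]C#C[Si](C)(C)C | intermediate
13 | benzyl N-[(2S)-3-oxo-5-(trimethylsilyl)pent-4-yn-2-yl]carbamate | C[C@H](NC(=O)OCc1ccccc1)C(=O)C#C[Si](C)(C)C | intermediate
14 | benzyl N-[(2S,3S)-3-hydroxy-5-(trimethylsilyl)pent-4-yn-2-yl]carbamate | C[C@H](NC(=O)OCc1ccccc1)[C@@H](O)C#C[Si](C)(C)C | intermediate
15 | benzyl N-[(2S,3S)-3-[(tert-butyldimethylsilyl)oxy]-5-(trimethylsilyl)pent-4-yn-2-yl]carbamate | C[C@H](NC(=O)OCc1ccccc1)[C@@H](O[Si](C)(C)C(C)(C)C)C#C[Si](C)(C)C | intermediate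
16 | benzyl N-[(2S,3S)-3-[(tert-butyldimethylsilyl)oxy]pent-4-yn-2-yl]carbamate | C[C@H](NC(=O)OCc1ccccc1)[C@@H](O[Si](C)(C)C(C)(C)C)C#C | intermediate
17 | methyl 9-chloro-9-oxononanoate | COC(=O)CCCCCCCC(=O)Cl | starting material
18 | methyl (12S,13S)-13-{[(benzyloxy)carbonyl]amino}-12-[(tert-butyldimethylsilyl)oxy]-9-oxotetradec-10-ynoate | C[C@H](NC(=O)OCc1ccccc1)[C@@H](O[Si](C)(C)C(C)(C)C)C#CC(=O)CCCCCCCC(=O)OC | intermediate
19 | methyl 8-[(2S,3S)-3-[(tert-butyldimethylsilyl)oxy]-2-methyl-2,3,4,5-tetrahydropyridin-6-yl]octanoate | C[C@H]1[C@@H](O[Si](C)(C)C(C)(C)C)CCC(CCCCCCCC(=O)OC)=N1 | intermediate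
20 | methyl 8-[(2R,5S,6S)-5-[(tert-butyldimethylsilyl)oxy]-6-methylpiperidin-2-yl]octanoate | C[C@H]1[C@@H](O[Si](C)(C)C(C)(C)C)CC[C@@H](CCCCCCCC(=O)OC)N1 | intermediate
21 | tert-butyl (2S,3S,6R)-3-[(tert-butyldimethylsilyl)oxy]-6-(8-methoxy-8-oxooctyl)-2-methylpiperidine-1-carboxylate | C[C@H]1[C@@H](O[Si](C)(C)C(C)(C)C)CC[C@@H](CCCCCCCC(=O)OC)N1C(=O)OC(C)(C)C | intermediate
22 | 8-[(2R,5S,6S)-1-(tert-butoxycarbonyl)-5-[(tert-butyldimethylsilyl)oxy]-6-methylpiperidin-2-yl]octanoic acid | C[C@H]1[C@@H](O[Si](C)(C)C(C)(C)C)CC[C@@H](CCCCCCCC(=O)O)N1C(=O)OC(C)(C)C | intermediate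
23 | mixed 2,4,6-trichlorobenzoic anhydride of acid 22 | C[C@H]1[C@@H](O[Si](C)(C)C(C)(C)C)CC[C@@H](CCCCCCCC(=O)OC(=O)c2c(Cl)cc(Cl)cc2Cl)N1C(=O)OC(C)(C)C | intermediate
24 | (1S,2S,3R)-2-azido-3-{8-[(tert-butyldimethylsilyl)oxy]octyl}-2-methylcyclopentyl 8-[(2R,5S,6S)-1-(tert-butoxycarbonyl)-5-[(tert-butyldimethylsilyl)oxy]-6-methylpiperidin-2-yl]octanoate | C[C@]1(N=[N+]=[N-])[C@H](CCCCCCCCO[Si](C)(C)C(C)(C)C)CC[C@@H]1OC(=O)CCCCCCC[C@@H]2CC[C@H](O[Si](C)(C)C(C)(C)C)[C@H](C)N2C(=O)OC(C)(C)C | intermediate
25 | (1S,2S,3R)-2-azido-3-(8-hydroxyoctyl)-2-methylcyclopentyl 8-[(2R,5S,6S)-1-(tert-butoxycarbonyl)-5-hydroxy-6-methylpiperidin-2-yl]octanoate | C[C@]1(N=[N+]=[N-])[C@H](CCCCCCCCO)CC[C@@H]1OC(=O)CCCCCCC[C@@H]2CC[C@H](O)[C@H](C)N2C(=O)OC(C)(C)C | intermediate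
26 | 8-[(1R,2S,3S)-2-azido-3-({8-[(2R,5S,6S)-1-(tert-butoxycarbonyl)-5-hydroxy-6-methylpiperidin-2-yl]octanoyl}oxy)-2-methylcyclopentyl]octanoic acid | C[C@]1(N=[N+]=[N-])[C@H](CCCCCCCC(=O)O)CC[C@@H]1OC(=O)CCCCCCC[C@@H]2CC[C@H](O)[C@H](C)N2C(=O)OC(C)(C)C | intermediate
27 | mixed 2,4,6-trichlorobenzoic anhydride of seco acid 26 | C[C@]1(N=[N+]=[N-])[C@H](CCCCCCCC(=O)OC(=O)c3c(Cl)cc(Cl)cc3Cl)CC[C@@H]1OC(=O)CCCCCCC[C@@H]2CC[C@H](O)[C@H](C)N2C(=O)OC(C)(C)C | intermediate
28 | N-Boc azido macrodilactone | C[C@]1(N=[N+]=[N-])[C@@H]2CCCCCCCC(=O)O[C@H]3CC[C@@H](CCCCCCCC(=O)O[C@H]1CC2)N(C(=O)OC(C)(C)C)[C@H]3C | intermediate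
29 | azido macrodilactone with free piperidine nitrogen (rearrangement precursor) | C[C@]1(N=[N+]=[N-])[C@@H]2CCCCCCCC(=O)O[C@H]3CC[C@@H](CCCCCCCC(=O)O[C@H]1CC2)N[C@H]3C | intermediate
30 | aminodiazonium piperidinium bis(triflate) of 29 | C[C@]1(N[N+]#N)[C@@H]2CCCCCCCC(=O)O[C@H]3CC[C@@H](CCCCCCCC(=O)O[C@H]1CC2)[NH2+][C@H]3C.[O-]S(=O)(=O)C(F)(F)F.[O-]S(=O)(=O)C(F)(F)F | intermediate
31 | iminium piperidinium bis(triflate) of the target | CC1=[NH+][C@@H]2CCCCCCCC(=O)O[C@H]3CC[C@@H](CCCCCCCC(=O)O[C@H]1CC2)[NH2+][C@H]3C.[O-]S(=O)(=O)C(F)(F)F.[O-]S(=O)(=O)C(F)(F)F | intermediate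
32 | target CNP0304114.1 | CC1=N[C@@H]2CCCCCCCC(=O)O[C@H]3CC[C@@H](CCCCCCCC(=O)O[C@H]1CC2)N[C@H]3C | target

**Count**

Total: 17 steps. Longest linear sequence: 13 steps (steps 5 to 11, then 12 to 17).

**Steps most likely to fail**

Step 17. The protonated azide may lose hydrazoic acid by heterolysis, possibly assisted by the trans acyloxy group, or the wrong substituent may migrate. The fallback sets out from 28 and moves the leaving group from dinitrogen to a sulfonate on nitrogen, so that no strong acid and no C–N ionisation are involved. Staudinger reduction (PMe3, THF/H2O) should give the primary tert-alkyl amine F1, whose trans relation to the ester disfavours O-to-N acyl transfer. Bis(4-nitrobenzenesulfonyl) peroxide with K2CO3 in EtOAc at −78 °C should give the N-(4-nitrobenzenesulfonyloxy)amine F2. On warming, F2 should undergo the Stieglitz-type carbon-to-nitrogen shift to the N-Boc imine F3. TFA followed by NaHCO3 then returns to the route at 32.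

Step 2. Enantiofacial discrimination on the α-substituted enone may be insufficient, or 1,2-addition and incomplete O-silylation may intervene. The fallback sets out from 2 and 3 and replaces asymmetric catalysis by resolution. Grignard reagent 4 is added with CuBr·SMe2 and TMSCl in THF at −78 °C without a chiral ligand, giving 5 together with the enantiomeric magnesium enolate F4, and hence 6 together with the enantiomeric silyl enol ether F5. Azidation as in step 3 gives 7 together with the enantiomeric azido ketone F6. Preparative chromatography on a chiral stationary phase separates the two, and 7 re-enters the route at step 4.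

Step 4. Hydride may be delivered to the wrong face, because the polar azide favours attack anti to itself and so opposes the steric bias. The fallback sets out from 7 and replaces the selective step by a separate-and-recycle loop. Unselective reduction (NaBH4, MeOH, −20 °C) gives 8 together with the C1-epimeric (1R,2S,3R)-alcohol F7, and the two are separated by chromatography. F7 is oxidised back to 7 with Dess–Martin periodinane and resubmitted; the loop returns to the route at 8.

**Further compounds**

F1 | step 17 | N-Boc macrodilactone with a primary amine in place of the azide | C[C@]1(N)[C@@H]2CCCCCCCC(=O)O[C@H]3CC[C@@H](CCCCCCCC(=O)O[C@H]1CC2)N(C(=O)OC(C)(C)C)[C@H]3C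
F2 | step 17 | N-(4-nitrobenzenesulfonyloxy)amine of F1 | C[C@]1(NOS(=O)(=O)c4ccc(cc4)[N+](=O)[O-])[C@@H]2CCCCCCCC(=O)O[C@H]3CC[C@@H](CCCCCCCC(=O)O[C@H]1CC2)N(C(=O)OC(C)(C)C)[C@H]3C
F3 | step 17 | N-Boc derivative of the target imine | CC1=N[C@@H]2CCCCCCCC(=O)O[C@H]3CC[C@@H](CCCCCCCC(=O)O[C@H]1CC2)N(C(=O)OC(C)(C)C)[C@H]3C
F4 | step 2 | bromomagnesium (3S)-3-{8-[(tert-butyldimethylsilyl)oxy]octyl}-2-methylcyclopent-1-en-1-olate (enantiomer of 5) | CC1=C(O[Mg]Br)CC[C@@H]1CCCCCCCCO[Si](C)(C)C(C)(C)C
F5 | step 2 | tert-butyldimethyl({8-[(1S)-2-methyl-3-(trimethylsilyloxy)cyclopent-2-en-1-yl]octyl}oxy)silane (enantiomer of 6) | CC1=C(O[Si](C)(C)C)CC[C@@H]1CCCCCCCCO[Si](C)(C)C(C)(C)C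
F6 | step 2 | (2R,3S)-2-azido-3-{8-[(tert-butyldimethylsilyl)oxy]octyl}-2-methylcyclopentan-1-one (enantiomer of 7) | C[C@@]1(N=[N+]=[N-])[C@@H](CCCCCCCCO[Si](C)(C)C(C)(C)C)CCC1=O
F7 | step 4 | (1R,2S,3R)-2-azido-3-{8-[(tert-butyldimethylsilyl)oxy]octyl}-2-methylcyclopentan-1-ol (C1 epimer of 8) | C[C@]1(N=[N+]=[N-])[C@H](CCCCCCCCO[Si](C)(C)C(C)(C)C)CC[C@H]1O
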